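**Plan**
- Retrosynthesis: the C13 silyl ether and the C3–Br bond (from an axial C3 alcohol, itself from a C3 ketone) are adjusted last; ring A is cut at C1–C2 (aldol condensation); ring B is cut at C5–C6 and C9–C10 ([4+2]).
- Forward: an (R)-linalool-derived 2-silyloxy diene (C6–C9 with the C11–C16 chain) and an E keto enal (C1, C10, C5, C4, C3, C2) are joined by cycloaddition to give ring B; base then closes ring A.
- Enabling feature: ring B is the cyclohexene C5–C6–C7–C8–C9–C10. Its C7=C8 bond is the enol-ether bond of a Diels–Alder adduct, C5 and C10 are the two carbons of an E alkene, C9 is a diene terminus, and the C11 chain lies anti to the C20 methyl, as an endo adduct requires.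
- Finishing: enol silane → enol triflate → C7–H; enone → ketone → axial alcohol → equatorial bromide; desilylation.
- Stereochemistry: C13 comes from (R)-linalool; C5/C10 from the enal geometry; C9 from the endo transition state; the absolute sense from an (R)-prolinol-derived oxazaborolidinium catalyst; C3 from equatorial hydride delivery followed by SN2 inversion.

Key step: step 9

Remark on labels: C1–C20 are labdane-type atom labels only. The CIP descriptor of C9 changes between S and R with the substituent on C7; no ring centre is inverted anywhere except C3 in step 15.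

Assumption: the facial sense in step 9 is taken from the accepted pre-transition-state model for α-substituted enals on cationic oxazaborolidines (formyl C–H against the ring oxygen, s-trans enal stacked on the neighbouring phenyl group), which predicts si-face attack at C10 with the (R)-prolinol catalyst. If this hindered enal responded in the opposite sense, the (S)-catalyst would be used and nothing else changes.

**Route**

Step 1
Reactants: 1 (R)-linalool
Product: 2 triethyl{[(3R)-3,7-dimethylocta-1,6-dien-3-yl]oxy}silane
Conditions: Et3SiOTf, 2,6-lutidine, CH2Cl2, −78 → 0 °C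
Reagents that add atoms: triethylsilyl trifluoromethanesulfonate, CC[Si](CC)(CC)OS(=O)(=O)C(F)(F)F
Why: A silyl triflate with a hindered pyridine base silylates tertiary alcohols cleanly (silyl ether protection), leaving the C13 centre and both alkenes untouched.

Step 2
Reactants: 2 triethyl{[(3R)-3,7-dimethylocta-1,6-dien-3-yl]oxy}silane
Product: 4 (2E,6R)-2,6-dimethyl-6-(triethylsilyloxy)octa-2,7-dienal, via allylic alcohol 3 (not isolated)
Conditions: SeO2 (0.3 equiv), t-BuOOH, salicylic acid (cat.), CH2Cl2, rt; filter; MnO2, CH2Cl2, rt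
Reagents that add atoms: tert-butyl hydroperoxide, CC(C)(C)OO; selenium dioxide, O=[Se]=O
Why: Allylic oxidation by SeO2 (ene reaction then [2,3]-sigmatropic shift) attacks the E methyl group of the trisubstituted alkene, the vinyl group having no allylic hydrogen, and MnO2 converges the alcohol/aldehyde mixture on the E enal.

Step 3
Reactants: 4 (2E,6R)-2,6-dimethyl-6-(triethylsilyloxy)octa-2,7-dienal
Product: 5 (3E,7R)-3,7-dimethyl-7-(triethylsilyloxy)nona-3,8-dien-2-ol (both C2 epimers)
Conditions: MeMgBr, THF, −78 °C; then H2O
Reagents that add atoms: methylmagnesium bromide, C[Mg]Br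
Why: Grignard 1,2-addition to the α-branched enal; the new carbinol centre forms unselectively and is erased in step 4.

Step 4
Reactants: 5 (3E,7R)-3,7-dimethyl-7-(triethylsilyloxy)nona-3,8-dien-2-ol
Product: 6 (3E,7R)-3,7-dimethyl-7-(triethylsilyloxy)nona-3,8-dien-2-one
Conditions: Dess–Martin periodinane, NaHCO3, CH2Cl2, 0 °C → rt
Reagents that add atoms: none
Why: Dess–Martin oxidation of a secondary allylic alcohol under bicarbonate buffering gives the enone without touching the alkene geometry or the silyl ether.

Step 5
Reactants: 6 (3E,7R)-3,7-dimethyl-7-(triethylsilyloxy)nona-3,8-dien-2-one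
Product: 7 (3E,7R)-3,7-dimethyl-7-(triethylsilyloxy)-2-(triisopropylsilyloxy)nona-1,3,8-triene
Conditions: i-Pr3SiOTf, Et3N, CH2Cl2, 0 °C
Reagents that add atoms: triisopropylsilyl trifluoromethanesulfonate, CC(C)[Si](C(C)C)(C(C)C)OS(=O)(=O)C(F)(F)F
Why: Soft enolisation (silyl triflate/amine) of the methyl ketone at its only α-CH3 gives the cross-conjugated 2-silyloxy diene with the E alkene retained.

Step 6
Reactants: 8 ethyl 2,2-dimethyl-3-oxobutanoate
Product: 9 2,2-dimethylbutane-1,3-diol (racemic)
Conditions: LiAlH4, Et2O, 0 °C → rt; aqueous work-up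
Reagents that add atoms: none
Why: Hydride reduction of ester and ketone gives the 1,3-diol; its carbinol centre is irrelevant because both hydroxyls are re-oxidised.

Step 7
Reactants: 9 2,2-dimethylbutane-1,3-diol
Product: 10 2,2-dimethyl-3-oxobutanal
Conditions: (COCl)2, DMSO, CH2Cl2, −78 °C; Et3N, → 0 °C; used as a concentrated solution
Reagents that add atoms: none
Why: Swern oxidation converts both hydroxyls under non-aqueous conditions; the quaternary α-carbon rules out enolisation, so the β-keto aldehyde can neither aldolise nor eliminate.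

Step 8
Reactants: 10 2,2-dimethyl-3-oxobutanal; 11 2-(triphenylphosphoranylidene)propanal
Product: 12 (2E)-2,4,4-trimethyl-5-oxohex-2-enal
Conditions: toluene, 90 °C (sealed tube)
Reagents that add atoms: none
Why: Wittig olefination with the stabilised formyl ylide is selective for the aldehyde over the hindered ketone and gives the E trisubstituted enal.

Step 9
Reactants: 7 (3E,7R)-3,7-dimethyl-7-(triethylsilyloxy)-2-(triisopropylsilyloxy)nona-1,3,8-triene; 12 (2E)-2,4,4-trimethyl-5-oxohex-2-enal
Product: 13 (1S,2S,6S)-1,3-dimethyl-6-(2-methyl-3-oxobutan-2-yl)-2-[(3R)-3-methyl-3-(triethylsilyloxy)pent-4-en-1-yl]-4-(triisopropylsilyloxy)cyclohex-3-ene-1-carbaldehyde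
Conditions: (3aR)-1-(2-methylphenyl)-3,3-diphenyltetrahydro-1H,3H-pyrrolo[1,2-c][1,3,2]oxazaborole (20 mol %), Tf2NH (17 mol %), 12 (1.5 equiv), CH2Cl2, −78 → −30 °C; Et3N quench
Reagents that add atoms: none
Why: The N-protonated oxazaborolidine binds the formyl oxygen of 12, and the activated s-trans enal is attacked by the s-cis diene 7 in a concerted, asynchronous [4+2] in which C6 (the CH2 terminus of the dienol ether) bonds to the β-carbon C5 slightly ahead of C9 bonding to the α-carbon C10. The closest known reaction type is the chiral oxazaborolidinium-catalysed Diels–Alder reaction of 2-silyloxy-1,3-dienes with α-substituted enals. Ring B closes by intermolecular cycloaddition, the bonds C5–C6 and C9–C10 joining a four-carbon and a two-carbon unit into the cyclohexene. C5 and C10 are fixed relative to each other by suprafacial addition to the E alkene (C4 and C1 trans); C9 is fixed relative to C10 by the endo transition state, which puts the formyl group under the diene and cis to the E-disposed C11 chain while the methyl and tert-alkyl groups stay exo; the absolute sense comes from the catalyst, whose phenyl group covers the re face of C10 so that the diene adds to its si face, the remote C13 centre being a spectator. The step needs regioselectivity (the silyloxy group on C7 and the alkyl group on C9 both direct C6 to C5), activation of the aldehyde over the ketone (the ketone is neopentyl and a weaker donor), and cycloaddition over Mukaiyama aldol addition at the formyl carbon (the bulky boron complex screens the carbonyl carbon and the reaction is run cold).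

Step 10
Reactants: 13 ring-B cycloadduct
Product: 15 bicyclic enone with Δ1-3-ketone, 7-OTIPS enol ether and 13-OTES (5S,9R,10S,13R), via β-hydroxy ketone 14 (not isolated)
Conditions: KOt-Bu (0.3 equiv), t-BuOH/THF, 0 → 40 °C
Reagents that add atoms: none
Why: Intramolecular aldol condensation: the methyl ketone enolises only at C2 and the aldehyde cannot enolise, so 6-(enolexo)-exo-trig closure and E1cB dehydration should give a single enone on the trans ring fusion already fixed in 13, the bulky alkoxide sparing both silyl groups.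

Step 11
Reactants: 15 bicyclic enone with 7-OTIPS enol ether
Product: 17 C7 enol triflate of the Δ1-3-ketone (5S,9R,10S,13R), via cesium enolate 16 (not isolated)
Conditions: CsF, PhNTf2, DME, rt
Reagents that add atoms: N-phenylbis(trifluoromethanesulfonimide), O=S(=O)(N(c1ccccc1)S(=O)(=O)C(F)(F)F)C(F)(F)F
Why: Fluoride cleaves the enol Si–O bond to the regiodefined C7 enolate, which is O-sulfonylated in the same flask (enol silane to enol triflate exchange); the enone cannot enolise and the tertiary alkyl silyl ether is far slower to cleave.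

Step 12
Reactants: 17 C7 enol triflate
Product: 18 trienone with Δ1-3-ketone, Δ7, Δ14 and 13-OTES (5S,9S,10S,13R)
Conditions: Pd(OAc)2 (5 mol %), PPh3, n-Bu3N, HCO2H, DMF, 60 °C
Reagents that add atoms: none
Why: Palladium-catalysed formate reduction of an enol triflate (oxidative addition to zerovalent palladium, formate exchange, decarboxylation, C–H reductive elimination) replaces OTf by H with the C7=C8 bond kept in place; enone and vinyl group are tolerated.

Step 13
Reactants: 18 trienone
Product: 19 saturated 3-ketone with Δ7, Δ14 and 13-OTES (5S,9S,10S,13R)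
Conditions: [(Ph3P)CuH]6 (0.5 equiv), H2O, toluene/THF, rt
Reagents that add atoms: none
Why: The phosphine-ligated copper hydride transfers hydride to C1 in a conjugate sense and C2 is protonated by water (copper hydride conjugate reduction), leaving the isolated C7=C8 and C14=C15 alkenes alone; no stereocentre is formed.

Step 14
Reactants: 19 saturated 3-ketone
Product: 20 axial (3S)-alcohol with OH cis to H-5 and trans to C20 (3S,5S,9S,10S,13R)
Conditions: LiBH(s-Bu)3, THF, −78 °C; then H2O
Reagents that add atoms: none
Why: The bulky borohydride approaches the 4,4-dimethyl ketone along the equatorial trajectory, away from the axial hydrogens on C1 and C5, so C3 should emerge as the axial alcohol by substrate control.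

Step 15
Reactants: 20 axial (3S)-alcohol
Product: 21 equatorial (3R)-bromide, 13-OTES (3R,5S,9S,10S,13R)
Conditions: PPh3, CBr4, 2,6-lutidine, toluene, 0 → 60 °C
Reagents that add atoms: carbon tetrabromide, BrC(Br)(Br)Br
Why: Appel bromination: bromide displaces the phosphonium-activated axial oxygen from the rear (SN2), so inversion places bromine equatorial and cis to C20.

Step 16
Reactants: 21 equatorial (3R)-bromide, 13-OTES
Product: 22 (3R)-5-[(1S,4aS,6R,8aS)-6-bromo-2,5,5,8a-tetramethyl-1,4,4a,5,6,7,8,8a-octahydronaphthalen-1-yl]-3-methylpent-1-en-3-ol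
Conditions: HF·pyridine, pyridine, THF, 0 °C → rt
Reagents that add atoms: none
Why: Fluoride-driven cleavage of the tertiary silyl ether under buffered, non-basic conditions that should neither eliminate the secondary bromide nor ionise the tertiary allylic alcohol.

**Compound list**

1 | (R)-linalool, (3R)-3,7-dimethylocta-1,6-dien-3-ol | C=C[C@](C)(O)CCC=C(C)C | starting material
2 | triethyl{[(3R)-3,7-dimethylocta-1,6-dien-3-yl]oxy}silane | C=C[C@](C)(O[Si](CC)(CC)CC)CCC=C(C)C | intermediate
3 | (2E,6R)-2,6-dimethyl-6-(triethylsilyloxy)octa-2,7-dien-1-ol | C=C[C@](C)(O[Si](CC)(CC)CC)CC/C=C(\C)CO | intermediate (not isolated)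
4 | (2E,6R)-2,6-dimethyl-6-(triethylsilyloxy)octa-2,7-dienal | C=C[C@](C)(O[Si](CC)(CC)CC)CC/C=C(\C)C=O | intermediate
5 | (3E,7R)-3,7-dimethyl-7-(triethylsilyloxy)nona-3,8-dien-2-ol, both C2 epimers | C=C[C@](C)(O[Si](CC)(CC)CC)CC/C=C(\C)C(C)O | intermediate
6 | (3E,7R)-3,7-dimethyl-7-(triethylsilyloxy)nona-3,8-dien-2-one | C=C[C@](C)(O[Si](CC)(CC)CC)CC/C=C(\C)C(C)=O | intermediate
7 | (3E,7R)-3,7-dimethyl-7-(triethylsilyloxy)-2-(triisopropylsilyloxy)nona-1,3,8-triene | C=C[C@](C)(O[Si](CC)(CC)CC)CC/C=C(\C)C(=C)O[Si](C(C)C)(C(C)C)C(C)C | intermediate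
8 | ethyl 2,2-dimethyl-3-oxobutanoate | CCOC(=O)C(C)(C)C(C)=O | starting material
9 | 2,2-dimethylbutane-1,3-diol (racemic) | CC(O)C(C)(C)CO | intermediate
10 | 2,2-dimethyl-3-oxobutanal | CC(=O)C(C)(C)C=O | intermediate
11 | 2-(triphenylphosphoranylidene)propanal | CC(C=O)=P(c1ccccc1)(c1ccccc1)c1ccccc1 | starting material
12 | (2E)-2,4,4-trimethyl-5-oxohex-2-enal | O=C/C(C)=C/C(C)(C)C(C)=O | intermediate
13 | (1S,2S,6S)-1,3-dimethyl-6-(2-methyl-3-oxobutan-2-yl)-2-[(3R)-3-methyl-3-(triethylsilyloxy)pent-4-en-1-yl]-4-(triisopropylsilyloxy)cyclohex-3-ene-1-carbaldehyde (formyl cis to the C9 chain, trans to the C5 substituent) | C=C[C@](C)(O[Si](CC)(CC)CC)CC[C@H]1C(C)=C(O[Si](C(C)C)(C(C)C)C(C)C)C[C@H](C(C)(C)C(C)=O)[C@@]1(C)C=O | intermediate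
14 | ring-A aldol: trans-fused 1-hydroxy-3-ketone (C1 epimers), 7-OTIPS enol ether, 13-OTES; 5S,9R,10S,13R | C=C[C@](C)(O[Si](CC)(CC)CC)CC[C@H]1C(C)=C(O[Si](C(C)C)(C(C)C)C(C)C)C[C@@H]2C(C)(C)C(=O)CC(O)[C@]21C | intermediate (not isolated)
15 | (4aS,5R,8aS)-1,1,4a,6-tetramethyl-5-[(3R)-3-methyl-3-(triethylsilyloxy)pent-4-en-1-yl]-7-(triisopropylsilyloxy)-4a,5,8,8a-tetrahydronaphthalen-2(1H)-one | C=C[C@](C)(O[Si](CC)(CC)CC)CC[C@H]1C(C)=C(O[Si](C(C)C)(C(C)C)C(C)C)C[C@@H]2C(C)(C)C(=O)C=C[C@]21C | intermediate
16 | cesium C7 enolate of the Δ1-3-ketone; 5S,9R,10S,13R | C=C[C@](C)(O[Si](CC)(CC)CC)CC[C@H]1C(C)=C([O-])C[C@@H]2C(C)(C)C(=O)C=C[C@]21C.[Cs+] | intermediate (not isolated)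
17 | C7 enol triflate of the Δ1-3-ketone, 13-OTES; 5S,9R,10S,13R | C=C[C@](C)(O[Si](CC)(CC)CC)CC[C@H]1C(C)=C(OS(=O)(=O)C(F)(F)F)C[C@@H]2C(C)(C)C(=O)C=C[C@]21C | intermediate
18 | trans-fused trienone: Δ1-3-ketone, Δ7, Δ14, 13-OTES; 5S,9S,10S,13R | C=C[C@](C)(O[Si](CC)(CC)CC)CC[C@H]1C(C)=CC[C@@H]2C(C)(C)C(=O)C=C[C@]21C | intermediate
19 | trans-fused 3-ketone: Δ7, Δ14, 13-OTES; 5S,9S,10S,13R | C=C[C@](C)(O[Si](CC)(CC)CC)CC[C@H]1C(C)=CC[C@@H]2C(C)(C)C(=O)CC[C@]21C | intermediate
20 | axial 3-alcohol (OH cis to H-5, trans to C20): Δ7, Δ14, 13-OTES; 3S,5S,9S,10S,13R | C=C[C@](C)(O[Si](CC)(CC)CC)CC[C@H]1C(C)=CC[C@@H]2C(C)(C)[C@@H](O)CC[C@]21C | intermediate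
21 | equatorial 3-bromide (Br cis to C20): Δ7, Δ14, 13-OTES; 3R,5S,9S,10S,13R | C=C[C@](C)(O[Si](CC)(CC)CC)CC[C@H]1C(C)=CC[C@@H]2C(C)(C)[C@H](Br)CC[C@]21C | intermediate
22 | (3R)-5-[(1S,4aS,6R,8aS)-6-bromo-2,5,5,8a-tetramethyl-1,4,4a,5,6,7,8,8a-octahydronaphthalen-1-yl]-3-methylpent-1-en-3-ol (3R,5S,9S,10S,13R by atom label) | C=C[C@](C)(O)CC[C@H]1C(C)=CC[C@@H]2C(C)(C)[C@H](Br)CC[C@]21C | target

**Totals and risks**

Total step count: 16. Longest linear sequence: 13 steps (steps 1–5 and 9–16, from (R)-linalool).

Steps most likely to fail: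

Step 9. Bond formation at the neopentyl β-carbon C5 may be so slow that protodesilylation of the diene or 1,2-addition to the formyl carbon takes over, or the catalyst may discriminate the enal faces poorly. The fallback gives up catalyst control. It sets out from 7 and 12, which are combined without any acid in CH2Cl2 at about 12 kbar and room temperature. This pressure-accelerated thermal [4+2] tolerates hindered partners and cannot divert into acid-promoted aldol chemistry. The endo adduct should then form as 13 together with its diastereomer, the (1R,2R,6R)-configured ring-mirrored cycloadduct F1. The mixture is cyclised as in step 10, and the wanted enone is separated by preparative HPLC from the (5R,9S,10R,13R)-configured diastereomeric enone F2. The route is rejoined at 15.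

Step 15. The activated axial C3–O group has the axial H-2 and the axial C4 methyl antiperiplanar to it, so anti elimination or ionisation with methyl shift may outrun bromide attack at the neopentyl carbon, and prolonged heating may also erode the tertiary silyl ether. The fallback separates activation from substitution. It sets out from 20, which is converted with ClCH2SO2Cl and pyridine at 0 °C into the axial C3 chloromethanesulfonate F3, a small sulfonate suited to substitution at hindered secondary carbons. This is displaced with LiBr in N,N-dimethylformamide at 40–60 °C with inversion, and the route is rejoined at 21.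

Step 8. The weakly nucleophilic formyl ylide may react sluggishly with the neopentyl aldehyde while the volatile β-keto aldehyde is lost by evaporation or deacylation, and the product enal may be homologated a second time. The fallback changes the olefination and the oxidation level. It sets out from 10, which undergoes a Horner–Wadsworth–Emmons reaction with triethyl 2-phosphonopropanoate (NaH, THF, 0 °C) to give ethyl (2E)-2,4,4-trimethyl-5-oxohex-2-enoate F4. Ester and ketone are reduced with i-Bu2AlH (CH2Cl2, −78 °C) to (2E)-2,4,4-trimethylhex-2-ene-1,5-diol F5. Both hydroxyls are then oxidised with Dess–Martin periodinane, and the route is rejoined at 12.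

**Further compounds**

F1 | step 9 | (1R,2R,6R)-1,3-dimethyl-6-(2-methyl-3-oxobutan-2-yl)-2-[(3R)-3-methyl-3-(triethylsilyloxy)pent-4-en-1-yl]-4-(triisopropylsilyloxy)cyclohex-3-ene-1-carbaldehyde | C=C[C@](C)(O[Si](CC)(CC)CC)CC[C@@H]1C(C)=C(O[Si](C(C)C)(C(C)C)C(C)C)C[C@@H](C(C)(C)C(C)=O)[C@]1(C)C=O
F2 | step 9 | diastereomeric enone, ring centres of 15 inverted (5R,9S,10R,13R) | C=C[C@](C)(O[Si](CC)(CC)CC)CC[C@@H]1C(C)=C(O[Si](C(C)C)(C(C)C)C(C)C)C[C@H]2C(C)(C)C(=O)C=C[C@@]21C
F3 | step 15 | axial C3 chloromethanesulfonate of 20 (3S,5S,9S,10S,13R) | C=C[C@](C)(O[Si](CC)(CC)CC)CC[C@H]1C(C)=CC[C@@H]2C(C)(C)[C@@H](OS(=O)(=O)CCl)CC[C@]21C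
F4 | step 8 | ethyl (2E)-2,4,4-trimethyl-5-oxohex-2-enoate | CCOC(=O)/C(C)=C/C(C)(C)C(C)=O
F5 | step 8 | (2E)-2,4,4-trimethylhex-2-ene-1,5-diol (racemic) | OC/C(C)=C/C(C)(C)C(C)O
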